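At late times Thursday's run stands still: from 1.33 h to 8.00 h, with partner at 1.4 equiv, target reads 7.00 % on average and side product 93.1 %, together 100 % of the substrate charged, so that plateau is a finished count of one branching.

| setting | Tuesday's | Thursday's | flask |
|---|---|---|---|
| substrate | 0.084 M | 0.084 M | 0.084 M |
| partner | 0.90 equiv | 1.4 equiv | 0.900 equiv |
| second reagent | 1 equiv | 1 equiv | 1.00 equiv |
| remark | the very flask that is asked about, followed so far | run made earlier |  |
| time |  |  | 10 h |

Tuesday's run (percent of the substrate charged)

| time / min | target / % | side product / % |
|---|---|---|
| 25.0 | 5.1 | 61.5 |
| 50.0 | 5.0 | 75.1 |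
| 80.0 | 5.8 | 79.8 |
| 90.0 | 5.3 | 79.6 |
| 120 | 6.2 | 82.4 |

Thursday's run (percent of the substrate charged)

| time / h | target / % | side product / % |
|---|---|---|
| 1.33 | 7.2 | 92.6 |
| 3.00 | 6.8 | 93.2 |
| 4.00 | 7.4 | 93.1 |
| 6.00 | 7.1 | 93.1 |
| 8.00 | 6.5 | 93.4 |

(readings scatter by 0.3 percentage points)

1. amount of target at 10 h, in percent of the substrate charged
2. amount of side product at 10 h, in percent of the substrate charged

The suspected steps branch at the intermediate: target forms at a rate proportional to [second reagent][intermediate], side product at a rate proportional to [intermediate], so the ratio of the two rates contains [second reagent] but not [intermediate]. With x the target and y the side product as fractions of the substrate charged, and m the second reagent charged in equivalents, dx/dy = b(m − x), which integrates to x = m(1 − exp(−by)). Thursday's plateau reads b = 0.0780, the selectivity factor, target gained per side product formed for each equivalent of second reagent present.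

In the flask, which Tuesday's run follows, partner at 0.900 equiv is the limiting reagent, so x + y ends at 90.0 %; Tuesday's sum reads 88.6 % at 120 min, and the asked 10 h is longer, so that ceiling is taken as reached. Holding the share of target constant, Thursday's 6.99 % gives target 6.29 % in the flask. That constancy is the weak link, since each target consumes one second reagent; the closed form, fed with the remaining side product, gives 6.32 %, a shift below the scatter of 0.3 percentage points, and leaves side product 83.7 %.

The forecast, holding that “Neither product decays”, gives 6.4 % target and 83.6 % side product. The flask gives 6.30 % target and 83.7 % side product.

    substrate + partner → intermediate (k = 0.0280 M⁻¹ s⁻¹)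
    second reagent + intermediate → target (k = 0.00250 M⁻¹ s⁻¹)
    intermediate → side product (k = 0.00270 s⁻¹)

The flask's side product answer moves by 5 points once partner stands at 0.847 equiv or 0.955 equiv, the other amounts and the time held. In the flask [second reagent] ends at 93.7 % of its charge, and the share that the closed form leaves, exp(−by), with b at 0.0780 and y at 83.7 % comes to 93.7 %. The neighbouring flask raises second reagent to 2.50 equiv: m becomes 2.50, and with x + y again 90.0 % the closed form gives target 14.3 % and side product 75.7 %. Simulated, that neighbour holds target 14.3 % and side product 75.7 %.

The numbers in the tables come from a simulation for an exercise; the scatter is artificial.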